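**Strategy**

Everything rests on opening ring A at C3–C4 and treating O3–C3–C4–C19–O19 as a masked β-hydroxy ketone, an isoxazoline. C4, C18 and C19 are the isopropenyl group of (R)-carvone, whose ring becomes ring B with C17 on C8 and the carbonyl at C9. One intramolecular nitrile oxide cycloaddition forms C3–C4 and O–C19, closes ring A and the isoxazoline and creates quaternary C4. Its precursor is carvone bearing at C10 a methyl group and, trans to the isopropenyl group, a three-carbon chain ending in the C3 aldoxime. Ring B is then finished by γ-oxidation, reductive enol triflation and two cross-couplings.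

Key step: step 5

Remark: labdane numbers are used throughout (for monocyclic compounds as "future C n"); C18 is the 4α-methyl group, C19 the 4β-CH2O carbon, and β is the face of the C20 methyl group.

**Route**

Step 1
Reactants: 1 (R)-carvone; 2 iodomethane
Product: 4 6-methylcarvone as a mixture of epimers at future C10, via lithium enolate 3 (not isolated)
Conditions: LiN(i-Pr)2, THF, −78 °C; MeI, −78 → 0 °C
Reagents that add atoms: none
Why: Kinetic enolate alkylation: LiN(i-Pr)2 removes a proton of the CH2 next to the carbonyl (future C10) and the enolate is C-methylated, the configuration of the new centre being irrelevant because it is enolised again in step 2.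

Step 2
Reactants: 4 6-methylcarvone; 5 3-bromoprop-1-yne
Product: 7 6-methyl-6-(prop-2-ynyl)carvone with the propargyl group trans to the isopropenyl group, via lithium enolate 6 (not isolated)
Conditions: LiN(i-Pr)2, THF, −78 °C; DMPU, HC≡CCH2Br, −78 → −20 °C
Reagents that add atoms: none
Why: Enolate alkylation: the only remaining α-proton is removed and the reactive propargylic bromide attacks the tetrasubstituted enolate anti to the neighbouring isopropenyl group, which sets quaternary C10 with the chain trans and the methyl group cis to that group.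

Step 3
Reactants: 7 6-methyl-6-(prop-2-ynyl)carvone
Product: 9 keto aldehyde (3-oxopropyl chain on C10), via alkenylborane 8 (not isolated)
Conditions: (c-C6H11)2BH [from BH3·SMe2, cyclohexene], THF, 0 °C; then 30% H2O2, pH 7 phosphate buffer, 0 °C → rt
Reagents that add atoms: hydrogen peroxide, OO
Why: Anti-Markovnikov alkyne hydroboration–oxidation: the bulky dialkylborane adds to the terminal alkyne much faster than to the hindered 1,1-disubstituted alkene or the enone, and neutral peroxide oxidation of the alkenylborane gives the aldehyde without epoxidising the enone.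

Step 4
Reactants: 9 keto aldehyde
Product: 10 6-methyl-6-(3-oximinopropyl)carvone
Conditions: NH2OH·HCl, NaOAc, EtOH, 0 °C → rt
Reagents that add atoms: hydroxylamine hydrochloride, NO.Cl
Why: Oxime condensation, in which the unhindered aldehyde reacts while the conjugated C9 ketone with its quaternary neighbour does not.

Step 5
Reactants: 10 6-methyl-6-(3-oximinopropyl)carvone
Product: 13 isoxazoline-fused trans-decalin enone (C3=N–O–C19 ring on the β face of C4), via hydroximoyl chloride 11 (not isolated), via nitrile oxide 12 (not isolated)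
Conditions: NCS, pyridine (cat.), CHCl3, rt; then Et3N (slow addition), CHCl3, high dilution, 40 °C
Reagents that add atoms: none
Why: NCS chlorinates the aldoxime, Et3N removes HCl from hydroximoyl chloride 11, and nitrile oxide 12 adds to the isopropenyl alkene in a concerted [3+2] cycloaddition. The closest known reaction is the intramolecular nitrile oxide–alkene cycloaddition onto a 1,1-disubstituted alkene that leaves a quaternary ring-fusion carbon. Ring A closes through the C3–C4 bond as the six-membered carbocycle in the exo mode, with C19 outside it, and the isoxazoline closes through the O–C19 bond as the fused five-membered ring; the four-atom tether excludes the reverse regiochemistry, which would need a seven-membered carbocycle. C4 is the only new stereocentre and is set by the alkene face that the dipole reaches, that is, by which exocyclic carbon lies syn to the axial C20 methyl group during closure. The step needs C19 in that place and the C18 methyl group turned outward, an arrangement that spares the two methyl groups a 1,3-diaxial contact. The trans, diequatorial C5 and C10 substituents of 10 secure the trans ring fusion, whereas the face at C4 is biased by C20 alone, so this selectivity is the risk that the route carries; slow base addition at high dilution suppresses furoxan formation.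

Step 6
Reactants: 13 isoxazoline-fused trans-decalin enone
Product: 14 19-hydroxy-3,9-dione (4β-hydroxymethyl, 4α-methyl, 7-en-9-one)
Conditions: Mo(CO)6, MeCN/H2O (15:1), 80 °C
Reagents that add atoms: water, O
Why: Reductive N–O cleavage of the isoxazoline by Mo(CO)6 and hydrolysis of the resulting β-hydroxy imine (the known unmasking of isoxazolines) free the 3-oxo-19-hydroxy unit, while the enone is inert and quaternary C4 rules out dehydration or epimerisation.

Step 7
Reactants: 14 19-hydroxy-3,9-dione
Product: 15 3α,19-diol enone
Conditions: Me4NBH(OAc)3, AcOH/MeCN, −30 → 0 °C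
Reagents that add atoms: none
Why: Hydroxyl-directed reduction (Saksena–Evans type): the C19 alkoxyborohydride delivers hydride within the molecule to the β face of C3, which sets the axial 3α-hydroxyl, and the reagent leaves the enone, which has no directing hydroxyl, untouched.

Step 8
Reactants: 15 3α,19-diol enone; 16 3-methylbutanoic anhydride
Product: 17 3α,19-bis(3-methylbutanoate) enone
Conditions: 16 (3 equiv), DMAP (0.2 equiv), pyridine, CH2Cl2, rt → 40 °C
Reagents that add atoms: 3-methylbutanoic anhydride (second equivalent of 16), CC(C)CC(=O)OC(=O)CC(C)C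
Why: DMAP-catalysed acylation in which each hydroxyl group takes one acyl group from one molecule of the anhydride, the primary C19 hydroxyl reacting first and the axial C3 hydroxyl, the only other one present, following on warming with the excess reagent.

Step 9
Reactants: 17 3α,19-bis(3-methylbutanoate) enone
Product: 18 7-ene-6,9-dione
Conditions: Pd(OH)2/C (cat.), t-BuOOH, K2CO3 (0.25 equiv), CH2Cl2, 4 °C → rt
Reagents that add atoms: tert-butyl hydroperoxide, CC(C)(C)OO
Why: Allylic C–H oxidation of an α,β-enone to the ene-1,4-dione with t-BuOOH (a known enone γ-oxidation): C6 is the only methylene whose radical is conjugated with the enone, and the small amount of carbonate at low temperature should leave C5 and the esters untouched.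

Step 10
Reactants: 18 7-ene-6,9-dione
Product: 20 C9 enol triflate 6-ketone (C8=C9), via lithium enolate 19 (not isolated)
Conditions: LiBH(s-Bu)3, THF, −78 °C; then 2-[N,N-bis(trifluoromethylsulfonyl)amino]-5-chloropyridine, −78 → 0 °C; aq. NH4Cl
Reagents that add atoms: 2-[N,N-bis(trifluoromethylsulfonyl)amino]-5-chloropyridine, O=S(=O)(N(c1ccc(Cl)cn1)S(=O)(=O)C(F)(F)F)C(F)(F)F
Why: Conjugate reduction with enolate trapping: the bulky hydride adds to the unsubstituted C7 of the ene-dione, which gives only the C9 enolate because C10 is quaternary, and O-triflation at low temperature fixes the C8=C9 double bond.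

Step 11
Reactants: 20 C9 enol triflate 6-ketone
Product: 21 C9 enol triflate 6β-alcohol
Conditions: NaBH4, CeCl3·7H2O, MeOH/THF, −40 °C
Reagents that add atoms: none
Why: Luche-type carbonyl reduction: hydride attacks C6 from the α face because the β face is screened by the axial C20 methyl and C19 acyloxymethyl groups, which gives the axial 6β-alcohol, and the esters and the vinyl triflate survive at low temperature.

Step 12
Reactants: 21 C9 enol triflate 6β-alcohol; 22 tributyl(vinyl)stannane
Product: 23 9-vinyl 6β-alcohol (C8=C9–C11=C12 diene)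
Conditions: Pd(PPh3)4 (cat.), LiCl, THF, 65 °C
Reagents that add atoms: none
Why: Stille coupling of a vinyl triflate with a vinylstannane, promoted by LiCl under neutral conditions, which tolerates the esters and the free hydroxyl and is established for crowded 2,6,6-trisubstituted cyclohexenyl triflates.

Step 13
Reactants: 24 but-2-ynoic acid
Product: 25 (E)-3-iodobut-2-enoic acid
Conditions: 57% aq. HI, 110 °C, sealed tube
Reagents that add atoms: hydrogen iodide, I
Why: Hydroiodination of a 2-ynoic acid: iodide adds to C3, and at this temperature the adducts should equilibrate to the more stable E acid with iodine trans to the carboxyl group.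

Step 14
Reactants: 23 9-vinyl 6β-alcohol; 25 (E)-3-iodobut-2-enoic acid
Product: 27 target acid, via alkylborane 26 (not isolated)
Conditions: 9-BBN, THF, rt; then 25, Pd(dppf)Cl2 (cat.), AsPh3, Cs2CO3, DMF/H2O, rt; aq. HCl to pH 3
Reagents that add atoms: none
Why: Hydroboration and B-alkyl Suzuki–Miyaura coupling: 9-BBN places boron on the terminal carbon of the vinyl group (the tetrasubstituted C8=C9 bond and the esters are inert), and the alkylborane couples with the vinyl iodide with retention of the E geometry, the acid travelling as its carboxylate.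

**Compound list**

1 | (R)-carvone | CC1=CC[C@H](CC1=O)C(C)=C | starting material
2 | iodomethane | CI | starting material
3 | lithium enolate of 1 (cross-conjugated, at future C10) | [Li+].CC1=CC[C@@H](C(C)=C)C=C1[O-] | intermediate (not isolated)
4 | 6-methylcarvone, both epimers at future C10 | CC1=CC[C@@H](C(C)=C)C(C)C1=O | intermediate
5 | 3-bromoprop-1-yne | C#CCBr | starting material
6 | lithium enolate of 4 | [Li+].CC1=CC[C@@H](C(C)=C)C(C)=C1[O-] | intermediate (not isolated)
7 | 6-methyl-6-(prop-2-ynyl)carvone, propargyl trans and methyl cis to the isopropenyl group | CC1=CC[C@@H](C(C)=C)[C@](C)(CC#C)C1=O | intermediate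
8 | (E)-alkenyl(dicyclohexyl)borane from 7 | CC1=CC[C@@H](C(C)=C)[C@](C)(C/C=C/B(C2CCCCC2)C2CCCCC2)C1=O | intermediate (not isolated)
9 | keto aldehyde, 6-methyl-6-(3-oxopropyl)carvone | CC1=CC[C@@H](C(C)=C)[C@](C)(CCC=O)C1=O | intermediate
10 | 6-methyl-6-(3-oximinopropyl)carvone (oxime geometry not defined) | CC1=CC[C@@H](C(C)=C)[C@](C)(CCC=NO)C1=O | intermediate
11 | hydroximoyl chloride of 10 | CC1=CC[C@@H](C(C)=C)[C@](C)(CCC(Cl)=NO)C1=O | intermediate (not isolated)
12 | nitrile oxide | CC1=CC[C@@H](C(C)=C)[C@](C)(CCC#[N+][O-])C1=O | intermediate (not isolated)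
13 | isoxazoline-fused trans-decalin enone: 5α-H, 10β-methyl, 8-methyl-7-en-9-one, C18 α-methyl and C3=N–O–C19 ring on the β face of C4 | CC1=CC[C@H]2[C@@]3(C)CON=C3CC[C@]2(C)C1=O | intermediate
14 | 19-hydroxy-3,9-dione: 4β-hydroxymethyl-4α,8,10β-trimethyl-5α-decal-7-ene-3,9-dione | CC1=CC[C@H]2[C@@](C)(CO)C(=O)CC[C@]2(C)C1=O | intermediate
15 | 3α,19-diol enone | CC1=CC[C@H]2[C@@](C)(CO)[C@H](O)CC[C@]2(C)C1=O | intermediate
16 | 3-methylbutanoic anhydride | CC(C)CC(=O)OC(=O)CC(C)C | starting material
17 | 3α,19-bis(3-methylbutanoate) of 15 | CC1=CC[C@H]2[C@@](C)(COC(=O)CC(C)C)[C@H](OC(=O)CC(C)C)CC[C@]2(C)C1=O | intermediate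
18 | 7-ene-6,9-dione of 17 | CC1=CC(=O)[C@H]2[C@@](C)(COC(=O)CC(C)C)[C@H](OC(=O)CC(C)C)CC[C@]2(C)C1=O | intermediate
19 | lithium C9 enolate of the 7,8-dihydro-6,9-dione (C8=C9–OLi) | [Li+].CC1=C([O-])[C@@]2(C)CC[C@@H](OC(=O)CC(C)C)[C@](C)(COC(=O)CC(C)C)[C@@H]2C(=O)C1 | intermediate (not isolated)
20 | C9 enol triflate 6-ketone | CC1=C(OS(=O)(=O)C(F)(F)F)[C@@]2(C)CC[C@@H](OC(=O)CC(C)C)[C@](C)(COC(=O)CC(C)C)[C@@H]2C(=O)C1 | intermediate
21 | C9 enol triflate 6β-alcohol | CC1=C(OS(=O)(=O)C(F)(F)F)[C@@]2(C)CC[C@@H](OC(=O)CC(C)C)[C@](C)(COC(=O)CC(C)C)[C@@H]2[C@H](O)C1 | intermediate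
22 | tributyl(vinyl)stannane | C=C[Sn](CCCC)(CCCC)CCCC | starting material
23 | 9-vinyl 6β-alcohol (8,11-diene) | CC1=C(C=C)[C@@]2(C)CC[C@@H](OC(=O)CC(C)C)[C@](C)(COC(=O)CC(C)C)[C@@H]2[C@H](O)C1 | intermediate
24 | but-2-ynoic acid | CC#CC(=O)O | starting material
25 | (E)-3-iodobut-2-enoic acid | C/C(I)=C\C(=O)O | intermediate
26 | B-alkyl-9-BBN adduct of 23 (boron on C12) | CC1=C(CCB2C3CCCC2CCC3)[C@@]2(C)CC[C@@H](OC(=O)CC(C)C)[C@](C)(COC(=O)CC(C)C)[C@@H]2[C@H](O)C1 | intermediate (not isolated)
27 | 3α,19-bis(3-methylbutanoyloxy)-6β-hydroxylabda-8,13E-dien-15-oic acid | CC1=C(CC/C(C)=C/C(=O)O)[C@@]2(C)CC[C@@H](OC(=O)CC(C)C)[C@](C)(COC(=O)CC(C)C)[C@@H]2[C@H](O)C1 | target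

**Step count and risks**

Total step count: 14. Longest linear sequence: 13 steps (steps 1–12 and 14, from (R)-carvone); step 13 prepares the coupling partner.

Steps most likely to fail:

1. Step 5 (key step). The nitrile oxide carbon is linear, so tether carbon C2 stays anti to nitrogen. The ring closure may therefore prefer the chair-like array in which the new C–O bond is equatorial and the C18 methyl group, not C19, lies syn to C20. That would reverse the facial selectivity at C4 and give the C4 epimer. The fallback sets out from 7 and comes back at 14. It exchanges the roles of the two exocyclic carbons: the equatorial carbon reached by the nitrile oxide oxygen becomes C18, and C19 enters already oxygenated. Ene chlorination of the isopropenyl group of 7 (Ca(OCl)2, CO2, CH2Cl2/H2O) gives allylic chloride F1. 4-Methoxyphenol and K2CO3 give aryl ether F2. Hydroboration–oxidation as in step 3 gives, through alkenylborane F3, aldehyde F4, and oximation gives oxime F5. NCS and Et3N lead through hydroximoyl chloride F6 and nitrile oxide F7 to cycloadduct F8, now through the chair-like array, with the new CH2–O bond on the α face (C18) and the aryloxymethyl group on the β face (C19). Mo(CO)6 gives hydroxy ketone F9, I2/PPh3/imidazole gives iodide F10, and Bu3SnH/AIBN at high stannane concentration gives methyl ketone F11. (NH4)2Ce(NO3)6 then removes the aryl group to give 14.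

2. Step 10. Regiocontrol may be lost: a carbonyl group may be reduced directly, or a proton may move within enolate 19 (C7–H is acidic) before the crowded oxygen is triflated. The fallback sets out from 18 and comes back at 20. RhCl(PPh3)3-catalysed 1,4-hydrosilylation of 18 with Et3SiH gives the isolable triethylsilyl enol ether F12. CsF and N-phenylbis(trifluoromethanesulfonimide) convert it into 20, so that no free enolate has to persist.

3. Step 9. Site selectivity may be poor or the oxidation incomplete: hydrogen may be abstracted from the C17 methyl group, or the reaction may stop at the C6 peroxide. The fallback sets out from 17 and comes back at 18. TBSOTf and Et3N give dienol silyl ether F13; only C6 can be deprotonated because C10 is quaternary. Dimethyldioxirane oxidises it at C6 to γ-hydroxy enone F14 (6α expected, either epimer serves), and Dess–Martin periodinane gives 18.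

**Further compounds**

F1 | step 5 | allylic chloride: 7 with CH2Cl in place of the isopropenyl methyl group | CC1=CC[C@@H](C(=C)CCl)[C@](C)(CC#C)C1=O
F2 | step 5 | 4-methoxyphenyl ether of the corresponding allylic alcohol | CC1=CC[C@@H](C(=C)COc2ccc(OC)cc2)[C@](C)(CC#C)C1=O
F3 | step 5 | (E)-alkenyl(dicyclohexyl)borane from F2 | CC1=CC[C@@H](C(=C)COc2ccc(OC)cc2)[C@](C)(C/C=C/B(C2CCCCC2)C2CCCCC2)C1=O
F4 | step 5 | keto aldehyde with aryloxymethyl alkene | CC1=CC[C@@H](C(=C)COc2ccc(OC)cc2)[C@](C)(CCC=O)C1=O
F5 | step 5 | oxime of F4 | CC1=CC[C@@H](C(=C)COc2ccc(OC)cc2)[C@](C)(CCC=NO)C1=O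
F6 | step 5 | hydroximoyl chloride of F5 | CC1=CC[C@@H](C(=C)COc2ccc(OC)cc2)[C@](C)(CCC(Cl)=NO)C1=O
F7 | step 5 | nitrile oxide from F6 | CC1=CC[C@@H](C(=C)COc2ccc(OC)cc2)[C@](C)(CCC#[N+][O-])C1=O
F8 | step 5 | isoxazoline with C3=N–O–C18 ring on the α face and 4β-(4-methoxyphenoxymethyl) group | CC1=CC[C@H]2[C@]3(COc4ccc(OC)cc4)CON=C3CC[C@]2(C)C1=O
F9 | step 5 | 18-hydroxy-19-(4-methoxyphenoxy)-3,9-dione | CC1=CC[C@H]2[C@](COc3ccc(OC)cc3)(CO)C(=O)CC[C@]2(C)C1=O
F10 | step 5 | 18-iodo-19-(4-methoxyphenoxy)-3,9-dione | CC1=CC[C@H]2[C@](COc3ccc(OC)cc3)(CI)C(=O)CC[C@]2(C)C1=O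
F11 | step 5 | 19-(4-methoxyphenoxy)-3,9-dione with 4α-methyl group | CC1=CC[C@H]2[C@](COc3ccc(OC)cc3)(C)C(=O)CC[C@]2(C)C1=O
F12 | step 10 | C9 triethylsilyl enol ether 6-ketone | CC1=C(O[Si](CC)(CC)CC)[C@@]2(C)CC[C@@H](OC(=O)CC(C)C)[C@](C)(COC(=O)CC(C)C)[C@@H]2C(=O)C1
F13 | step 9 | C9 tert-butyldimethylsilyl dienol ether (6,8-diene) of 17 | CC1=C(O[Si](C)(C)C(C)(C)C)[C@@]2(C)CC[C@@H](OC(=O)CC(C)C)[C@](C)(COC(=O)CC(C)C)[C@@H]2C=C1
F14 | step 9 | 6α-hydroxy-7-en-9-one of 17 | CC1=C[C@H](O)[C@H]2[C@@](C)(COC(=O)CC(C)C)[C@H](OC(=O)CC(C)C)CC[C@]2(C)C1=O
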